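**Retrosynthetic overview**

1. Numbering (eudesmane): ring A = C1–C5 + C10, ring B = C5–C10, C14 on C10, C15 on C4, C11–C13 on C7, C16 = the CH2 between C1 and the trione ring. The last bond, C16–trione, is made by reductive Knoevenagel alkylation of aldehyde 18 with the dearomatised acylphloroglucinol 22.
2. The C4 carbinol comes from a 4(15)-exocyclic alkene (epoxide, then hydride), the isopropenyl group from late methylenation of a C7 acetyl, and ring A from an intramolecular ene reaction that joins C2 to C3.
3. Ring B comes from an enantioselective Diels–Alder reaction of diene 9 (C6=C7–C8=C9) with the E-ene-trione 6 (C5=C10); the adduct holds 13 of the 16 carbons of the terpenoid half.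
4. Enabling feature: in ring B (C5–C6–C7–C8–C9–C10) the side-chain carbon C7 is para to the quaternary C10, and the two ring A bonds C10–C1 and C5–C4 are trans-diequatorial. This is the pattern left by a 2-substituted butadiene adding to an E-alkene whose C10 carries the stronger acceptor.
5. Ring order: ring B (step 5), ring A (step 8), then the preformed trione ring is attached (step 15).

Key step: step 5

The ligand in this step is defined as the enantiomer that leads to (1S,6S)-10.

**Route**

Step 1
Reactants: 1 ethyl 3-bromo-2-oxobutanoate; 2 triphenylphosphine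
Product: 4 ethyl 2-oxo-3-(triphenyl-λ5-phosphanylidene)butanoate, via phosphonium bromide 3 (not isolated)
Conditions: toluene, 50 °C; then aq. Na2CO3, CH2Cl2, 0 °C
Reagents that add atoms: none
Why: SN2 substitution of the α-bromo ketone by PPh3 and deprotonation of the salt should give the acyl-stabilised ylide (the route used for the parent pyruvate ylide); the racemic centre of 1 is lost.

Step 2
Reactants: 4 ethyl 2-oxo-3-(triphenyl-λ5-phosphanylidene)butanoate; 5 methylglyoxal
Product: 6 ethyl (3E)-3-methyl-2,5-dioxohex-3-enoate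
Conditions: 5 (1.5 equiv, monomer from the commercial aqueous solution), CH2Cl2, 40 °C
Reagents that add atoms: none
Why: Wittig olefination; the stabilised ylide should react only with the aldehyde carbonyl of 5 and give the E-alkene (oxoacetate and acetyl trans), which is also the thermodynamic isomer.

Step 3
Reactants: 7 but-3-yn-2-one
Product: 8 2-ethynyl-2-methyl-1,3-dioxolane
Conditions: TMSOCH2CH2OTMS, TMSOTf (1 mol %), CH2Cl2, −78 °C
Reagents that add atoms: 1,2-bis(trimethylsilyloxy)ethane, C[Si](C)(C)OCCO[Si](C)(C)C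
Why: Noyori ketalisation under aprotic conditions should protect the carbonyl group without conjugate addition to the ynone.

Step 4
Reactants: 8 2-ethynyl-2-methyl-1,3-dioxolane
Product: 9 2-(buta-1,3-dien-2-yl)-2-methyl-1,3-dioxolane
Conditions: ethylene (1 atm), second-generation Grubbs catalyst RuCl2(=CHPh)(H2IMes)(PCy3) (5 mol %), CH2Cl2, 40 °C
Reagents that add atoms: ethylene, C=C
Why: cross enyne metathesis of a terminal alkyne with ethylene should give the 2-substituted buta-1,3-diene in one step.

Step 5
Reactants: 6 ethyl (3E)-3-methyl-2,5-dioxohex-3-enoate; 9 2-(buta-1,3-dien-2-yl)-2-methyl-1,3-dioxolane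
Product: 10 ethyl 2-[(1S,6S)-6-acetyl-1-methyl-4-(2-methyl-1,3-dioxolan-2-yl)cyclohex-3-en-1-yl]-2-oxoacetate
Conditions: [Cu(tBu-box)](SbF6)2 (10 mol %, of the handedness that delivers (1S,6S)-10; tBu-box = 2,2'-(propane-2,2-diyl)bis(4-tert-butyl-4,5-dihydrooxazole)), 4 Å MS, CH2Cl2, −40 → −20 °C
Reagents that add atoms: none
Why: The 2-oxo ester of 6 binds the bis(oxazoline)–divalent copper cation as a five-membered chelate, which lowers the LUMO of the C5=C10 bond and makes C5 (β to the bound ketone) its most electrophilic carbon; diene 9 then adds in a concerted, asynchronous, suprafacial [4+2] cycloaddition whose leading bond runs from C6 (the terminus next to the substituted C7, largest HOMO coefficient) to C5 and whose second bond joins C9 to C10. The closest known reaction type is the copper–bis(oxazoline) catalysed Diels–Alder reaction of two-point-binding dienophiles such as 2-oxo-3-enoates. Ring B is the only ring closed, by intermolecular [4+2] cycloaddition, both new σ-bonds arising in one transition state. The two new stereocentres are tied to each other by the substrate and to the absolute sense by the catalyst: suprafacial addition to the E-alkene puts the oxoacetate on C10 and the acetyl on C5 trans (the later trans ring fusion), no endo/exo question exists because the diene termini are unsubstituted, and the tert-butyl groups of the ligand shield one face of the planar chelate to give (1S,6S)-10 with the quaternary C10 set. The step needs para regioselectivity and carbocyclic (not hetero-Diels–Alder) periselectivity: the chelated oxoacetate outranks the unbound acetyl as directing group so that C7 ends para to C10, and the methyl group on C10 disfavours bonding through the ketone oxygen, while any dihydropyran formed can relay to 10 by [3,3] shift.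

Step 6
Reactants: 10 ethyl 2-[(1S,6S)-6-acetyl-1-methyl-4-(2-methyl-1,3-dioxolan-2-yl)cyclohex-3-en-1-yl]-2-oxoacetate
Product: 11 ethyl 2-[(1S,2S,4S)-2-acetyl-1-methyl-4-(2-methyl-1,3-dioxolan-2-yl)cyclohexyl]-2-oxoacetate
Conditions: H2 (1 atm), Pd/C (5 %), EtOAc, 25 °C
Reagents that add atoms: none
Why: catalytic hydrogenation of the only C=C bond; hydrogen should be delivered to the face of C7=C8 opposite to the axial C10 methyl, which sets C7 (side chain cis to that methyl), and any 7-epimer is corrected in step 10, where this centre is equilibrated α to the ketone.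

Step 7
Reactants: 11 ethyl 2-[(1S,2S,4S)-2-acetyl-1-methyl-4-(2-methyl-1,3-dioxolan-2-yl)cyclohexyl]-2-oxoacetate
Product: 12 ethyl 2-[(1S,2R,4S)-1-methyl-4-(2-methyl-1,3-dioxolan-2-yl)-2-(prop-1-en-2-yl)cyclohexyl]prop-2-enoate
Conditions: Cp2Ti(μ-Cl)(μ-CH2)AlMe2 (Tebbe reagent, 2.5 equiv), pyridine, THF–toluene, −40 → 0 °C
Reagents that add atoms: Tebbe reagent (written as Cp2Ti=CH2·ClAlMe2), C[Al](C)Cl.C=[Ti](C1C=CC=C1)C1C=CC=C1
Why: Tebbe methylenation should convert both ketone carbonyls into 1,1-disubstituted alkenes (adding C2 and C3) while the ester and the ketal are left, and because the reagent is not basic the enolisable C5 centre keeps its configuration.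

Step 8
Reactants: 12 ethyl 2-[(1S,2R,4S)-1-methyl-4-(2-methyl-1,3-dioxolan-2-yl)-2-(prop-1-en-2-yl)cyclohexyl]prop-2-enoate
Product: 14 ethyl (1S,5R,7S,10S)-7-acetyl-10-methyl-4-methylidenedecalin-1-carboxylate, via ketal ester 13 (not isolated)
Conditions: EtAlCl2 (2.5 equiv), CH2Cl2, −78 → −20 °C; then PPTS, acetone–H2O, 45 °C
Reagents that add atoms: water, O
Why: Lewis acid promoted intramolecular ene reaction (type 2; the cation–olefin cyclisation of a 2-alkoxycarbonyl-1,5-diene): the isopropenyl CH2 (C3) attacks the aluminium-bound acrylate at C2 through a chair-like six-membered array in which the two side chains are trans-diequatorial, so ring A closes trans-fused, the tertiary C4 cation hands a C15 proton to C1 (six-centre transfer) to leave the 4(15)-exocyclic alkene with the C1 ester equatorial, and mild aqueous acid then removes the ketal.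

Step 9
Reactants: 14 ethyl (1S,5R,7S,10S)-7-acetyl-10-methyl-4-methylidenedecalin-1-carboxylate
Product: 15 ethyl (1S,4S,5S,7S,10S)-7-acetyl-10-methylspiro[decalin-4,2'-oxirane]-1-carboxylate
Conditions: mCPBA, NaHCO3, CH2Cl2, 0 °C
Reagents that add atoms: mCPBA, OOC(=O)c1cccc(Cl)c1
Why: Prilezhaev epoxidation of the only alkene; the peracid should approach the exocyclic C4=C15 bond from the equatorial side, away from the 1,3-diaxial C10 methyl, which puts the oxygen on C4 where the hydroxyl is needed.

Step 10
Reactants: 15 ethyl (1S,4S,5S,7S,10S)-7-acetyl-10-methylspiro[decalin-4,2'-oxirane]-1-carboxylate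
Product: 16 ethyl (1S,4S,5S,7S,10S)-10-methyl-7-(prop-1-en-2-yl)spiro[decalin-4,2'-oxirane]-1-carboxylate
Conditions: Ph3PCH3Br, KOtBu (excess), THF, 0 → 25 °C
Reagents that add atoms: methyltriphenylphosphonium bromide, C[P+](c1ccccc1)(c1ccccc1)c1ccccc1.[Br-]
Why: Wittig methylenation of the methyl ketone adds C12 and gives the isopropenyl group; the excess base first equilibrates C7 (and C1) to the equatorial epimers, and the epoxide and ester are inert to the ylide.

Step 11
Reactants: 16 ethyl (1S,4S,5S,7S,10S)-10-methyl-7-(prop-1-en-2-yl)spiro[decalin-4,2'-oxirane]-1-carboxylate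
Product: 17 (1S,4S,5S,7S,10R)-1-(hydroxymethyl)-4,10-dimethyl-7-(prop-1-en-2-yl)decalin-4-ol
Conditions: LiAlH4, THF, 0 → 40 °C
Reagents that add atoms: none
Why: hydride reduction; LiAlH4 should reduce the ester to the primary alcohol and open the 1,1-disubstituted epoxide at its CH2 carbon, which turns C15 into the axial methyl and leaves the equatorial tertiary hydroxyl with C4 untouched.

Step 12
Reactants: 17 (1S,4S,5S,7S,10R)-1-(hydroxymethyl)-4,10-dimethyl-7-(prop-1-en-2-yl)decalin-4-ol
Product: 18 (1S,4S,5S,7S,10S)-4-hydroxy-4,10-dimethyl-7-(prop-1-en-2-yl)decalin-1-carbaldehyde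
Conditions: Dess–Martin periodinane, NaHCO3, CH2Cl2, 0 → 25 °C
Reagents that add atoms: none
Why: Dess–Martin oxidation of the primary alcohol; the tertiary alcohol and the alkene do not react.

Step 13
Reactants: 19 phloroglucinol; 20 3-methylbutanoyl chloride
Product: 21 3-methyl-1-(2,4,6-trihydroxyphenyl)butan-1-one
Conditions: AlCl3, PhNO2–CH2Cl2, 0 → 40 °C
Reagents that add atoms: none
Why: Friedel–Crafts C-acylation of the electron-rich arene; one acyl group deactivates the ring against a second.

Step 14
Reactants: 21 3-methyl-1-(2,4,6-trihydroxyphenyl)butan-1-one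
Product: 22 3,5-dihydroxy-6,6-dimethyl-2-(3-methylbutanoyl)cyclohexa-2,4-dien-1-one
Conditions: NaOMe, MeI (2.1 equiv), MeOH, 0 → 25 °C
Reagents that add atoms: iodomethane, CI
Why: dearomative geminal C-methylation of an acylphloroglucinol (a known reaction of this class); the phenolate is methylated twice at one unsubstituted ring carbon and the stoichiometry limits over-methylation.

Step 15
Reactants: 18 (1S,4S,5S,7S,10S)-4-hydroxy-4,10-dimethyl-7-(prop-1-en-2-yl)decalin-1-carbaldehyde; 22 3,5-dihydroxy-6,6-dimethyl-2-(3-methylbutanoyl)cyclohexa-2,4-dien-1-one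
Product: 24 4-{[(1R,4S,5S,7S,10R)-4-hydroxy-4,10-dimethyl-7-(prop-1-en-2-yl)decalin-1-yl]methyl}-3,5-dihydroxy-6,6-dimethyl-2-(3-methylbutanoyl)cyclohexa-2,4-dien-1-one (CNP0490948.1), via alkylidene trione 23 (not isolated)
Conditions: Hantzsch ester (diethyl 2,6-dimethyl-1,4-dihydropyridine-3,5-dicarboxylate, 1.2 equiv), L-proline (20 mol %), CH2Cl2, 25 °C
Reagents that add atoms: none
Why: organocatalytic reductive Knoevenagel alkylation (aldehyde, cyclic 1,3-dicarbonyl, Hantzsch ester): condensation at the only free ring CH of 22 gives the alkylidene trione, which takes hydride at C16; C1 is epimerisable at the aldehyde and alkylidene stage and should settle with the side chain equatorial.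

**Compound list**

1 | ethyl 3-bromo-2-oxobutanoate (racemic) | CCOC(=O)C(=O)C(C)Br | starting material
2 | triphenylphosphine | c1ccc(cc1)P(c1ccccc1)c1ccccc1 | starting material
3 | (4-ethoxy-3,4-dioxobutan-2-yl)triphenylphosphonium bromide | CCOC(=O)C(=O)C(C)[P+](c1ccccc1)(c1ccccc1)c1ccccc1.[Br-] | intermediate
4 | ethyl 2-oxo-3-(triphenyl-λ5-phosphanylidene)butanoate | CCOC(=O)C(=O)C(C)=P(c1ccccc1)(c1ccccc1)c1ccccc1 | intermediate
5 | methylglyoxal (2-oxopropanal) | CC(=O)C=O | starting material
6 | ethyl (3E)-3-methyl-2,5-dioxohex-3-enoate | CCOC(=O)C(=O)/C(C)=C/C(C)=O | intermediate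
7 | but-3-yn-2-one | CC(=O)C#C | starting material
8 | 2-ethynyl-2-methyl-1,3-dioxolane | CC1(C#C)OCCO1 | intermediate
9 | 2-(buta-1,3-dien-2-yl)-2-methyl-1,3-dioxolane | CC1(C(=C)C=C)OCCO1 | intermediate
10 | ethyl 2-[(1S,6S)-6-acetyl-1-methyl-4-(2-methyl-1,3-dioxolan-2-yl)cyclohex-3-en-1-yl]-2-oxoacetate | CC1(OCCO1)C2=CC[C@](C)(C(=O)C(=O)OCC)[C@@H](C(C)=O)C2 | intermediate
11 | ethyl 2-[(1S,2S,4S)-2-acetyl-1-methyl-4-(2-methyl-1,3-dioxolan-2-yl)cyclohexyl]-2-oxoacetate | CC1(OCCO1)[C@H]2CC[C@](C)(C(=O)C(=O)OCC)[C@@H](C(C)=O)C2 | intermediate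
12 | ethyl 2-[(1S,2R,4S)-1-methyl-4-(2-methyl-1,3-dioxolan-2-yl)-2-(prop-1-en-2-yl)cyclohexyl]prop-2-enoate | CC1(OCCO1)[C@H]2CC[C@](C)(C(=C)C(=O)OCC)[C@@H](C(C)=C)C2 | intermediate
13 | ethyl (1S,5R,7S,10S)-10-methyl-4-methylidene-7-(2-methyl-1,3-dioxolan-2-yl)decalin-1-carboxylate (trans-fused, eudesmane numbering) | CC1(OCCO1)[C@H]2CC[C@]3(C)[C@@H](C(=O)OCC)CCC(=C)[C@H]3C2 | intermediate
14 | ethyl (1S,5R,7S,10S)-7-acetyl-10-methyl-4-methylidenedecalin-1-carboxylate | CC(=O)[C@H]1CC[C@]2(C)[C@@H](C(=O)OCC)CCC(=C)[C@H]2C1 | intermediate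
15 | ethyl (1S,4S,5S,7S,10S)-7-acetyl-10-methylspiro[decalin-4,2'-oxirane]-1-carboxylate (oxirane oxygen on the face away from the C10 methyl) | CC(=O)[C@H]1CC[C@]2(C)[C@@H](C(=O)OCC)CC[C@]3(OC3)[C@H]2C1 | intermediate
16 | ethyl (1S,4S,5S,7S,10S)-10-methyl-7-(prop-1-en-2-yl)spiro[decalin-4,2'-oxirane]-1-carboxylate | C=C(C)[C@H]1CC[C@]2(C)[C@@H](C(=O)OCC)CC[C@]3(OC3)[C@H]2C1 | intermediate
17 | (1S,4S,5S,7S,10R)-1-(hydroxymethyl)-4,10-dimethyl-7-(prop-1-en-2-yl)decalin-4-ol | C=C(C)[C@H]1CC[C@]2(C)[C@@H](CO)CC[C@](C)(O)[C@H]2C1 | intermediate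
18 | (1S,4S,5S,7S,10S)-4-hydroxy-4,10-dimethyl-7-(prop-1-en-2-yl)decalin-1-carbaldehyde | C=C(C)[C@H]1CC[C@]2(C)[C@@H](C=O)CC[C@](C)(O)[C@H]2C1 | intermediate
19 | phloroglucinol (benzene-1,3,5-triol) | Oc1cc(O)cc(O)c1 | starting material
20 | 3-methylbutanoyl chloride (isovaleryl chloride) | CC(C)CC(Cl)=O | starting material
21 | 3-methyl-1-(2,4,6-trihydroxyphenyl)butan-1-one | CC(C)CC(=O)c1c(O)cc(O)cc1O | intermediate
22 | 3,5-dihydroxy-6,6-dimethyl-2-(3-methylbutanoyl)cyclohexa-2,4-dien-1-one | CC(C)CC(=O)C1=C(O)C=C(O)C(C)(C)C1=O | intermediate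
23 | C16-alkylidene trione, the Knoevenagel adduct of 18 and 22 ((1R,4S,5S,7S,10R), C16=C geometry not defined) | C=C(C)[C@H]1CC[C@]2(C)[C@@H](C=C3C(=O)C(C)(C)C(=O)C(C(=O)CC(C)C)=C3O)CC[C@](C)(O)[C@H]2C1 | intermediate
24 | 4-{[(1R,4S,5S,7S,10R)-4-hydroxy-4,10-dimethyl-7-(prop-1-en-2-yl)decalin-1-yl]methyl}-3,5-dihydroxy-6,6-dimethyl-2-(3-methylbutanoyl)cyclohexa-2,4-dien-1-one | C=C(C)[C@H]1CC[C@]2(C)[C@@H](CC3=C(O)C(C)(C)C(=O)C(C(=O)CC(C)C)=C3O)CC[C@](C)(O)[C@H]2C1 | target

**Count**

Total step count: 15. Longest linear sequence: 11 steps (1, 2, 5–12, 15; the diene branch 3, 4, 5–12, 15 is equally long).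

**Steps most likely to fail**

Step 5. The chelated 2-oxo ester may react through its oxadiene (hetero-Diels–Alder) or with poor facial and regiochemical control, so that enantiopurity and the para orientation are lost. The fallback sets out from diene 9 and returns to the route at 10; it moves the directing carbonyl to a formyl group, for which oxazaborolidinium catalysis of α-methyl enals is established. Diene 9 and (2E)-2-methyl-4-oxopent-2-enal F1 (one operation from commercial 2,4-dimethylfuran: NBS, aqueous acetone, then pyridine for Z-to-E isomerisation) are combined with the triflimide-activated o-tolyl oxazaborolidine derived from diphenylprolinol (20 mol %, CH2Cl2, −78 °C; enantiomer chosen for the 1S,6S sense) to give the formyl adduct F2. LiC(SMe)3 (THF, −78 °C) adds to the formyl group only and gives the orthothioester carbinol F3. HgCl2/HgO in aqueous ethanol converts it into the α-hydroxy ester F4, and Dess–Martin oxidation of F4 gives 10.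

Step 8. The tertiary C4 cation may lose a ring proton instead of a C15 proton (endocyclic alkene isomers), or the Lewis acid may ionise the ketal and divert the isopropenyl group into a Prins closure onto C11. The fallback sets out from 11 and returns at 13; ring A is closed by an anionic Michael addition and the exocyclic methylene is installed afterwards. One equivalent of Ph3P=CH2 at −78 °C should methylenate only the more electrophilic 2-oxo ester carbonyl of 11 and give the acrylate ketone F5. Catalytic KOtBu in THF–tBuOH generates the methyl ketone enolate, whose CH2 terminus (C3) adds to the acrylate C2 to give the trans-decalin-4-one F6 with the ester equatorial. Tebbe methylenation of the C4 ketone of F6 gives 13, which is deketalised as in step 8.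

Step 15. Condensation at the hindered, α-branched aldehyde may be slow, and the alkylidene trione may be diverted before hydride transfer (oxa-Michael capture by the C4 hydroxyl after epimerisation at C1, or oligomerisation). The fallback sets out from 17 and returns at 24; the C16–trione bond is made by SN2 alkylation instead of condensation and reduction. Appel iodination of the primary hydroxyl of 17 (I2, PPh3, imidazole, CH2Cl2; the tertiary hydroxyl does not react) gives the iodide F7, and C-alkylation of the caesium enolate of 22 with F7 (Cs2CO3, DMF, 50 °C) gives 24 after separation from O-alkylated material.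

**Further compounds**

F1 | step 5 | (2E)-2-methyl-4-oxopent-2-enal | O=C/C(C)=C/C(C)=O
F2 | step 5 | (1S,6S)-6-acetyl-1-methyl-4-(2-methyl-1,3-dioxolan-2-yl)cyclohex-3-ene-1-carbaldehyde | CC1(OCCO1)C2=CC[C@](C)(C=O)[C@@H](C(C)=O)C2
F3 | step 5 | orthothioester carbinol: F2 with the formyl group changed to CH(OH)C(SMe)3 (carbinol epimers) | CC1(OCCO1)C2=CC[C@](C)(C(O)C(SC)(SC)SC)[C@@H](C(C)=O)C2
F4 | step 5 | α-hydroxy ester: F2 with the formyl group changed to CH(OH)CO2Et (carbinol epimers) | CC1(OCCO1)C2=CC[C@](C)(C(O)C(=O)OCC)[C@@H](C(C)=O)C2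
F5 | step 8 | ethyl 2-[(1S,2S,4S)-2-acetyl-1-methyl-4-(2-methyl-1,3-dioxolan-2-yl)cyclohexyl]prop-2-enoate | CC1(OCCO1)[C@H]2CC[C@](C)(C(=C)C(=O)OCC)[C@@H](C(C)=O)C2
F6 | step 8 | ethyl (1S,5S,7S,10S)-10-methyl-7-(2-methyl-1,3-dioxolan-2-yl)-4-oxodecalin-1-carboxylate (trans-fused, eudesmane numbering) | CC1(OCCO1)[C@H]2CC[C@]3(C)[C@@H](C(=O)OCC)CCC(=O)[C@H]3C2
F7 | step 15 | (1S,4S,5S,7S,10S)-1-(iodomethyl)-4,10-dimethyl-7-(prop-1-en-2-yl)decalin-4-ol | C=C(C)[C@H]1CC[C@]2(C)[C@@H](CI)CC[C@](C)(O)[C@H]2C1
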